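## The problem

The target is a flavone (2-arylchromen-4-one) with a hexasubstituted ring A: C5 hydroxyl, C6 prenyl, C7 methoxy and C8 prenyl, plus the two fusion carbons C4a and C8a. Ring C carries a third prenyl group at C3, and ring B is a 2,4,5-trihydroxyphenyl (hydroxyquinol) unit at C2. There is no stereocentre, so the whole difficulty is regiochemical: four different substituents must be placed on ring A and ring C must be fused to its two remaining carbons. The usual ways of attaching the C4 carbonyl to C4a (Friedel–Crafts or Fries acylation) would have to act on a pentasubstituted diprenylphenol under Lewis acid, which is unattractive. The three prenyl groups do not tolerate strong acid, electrophilic halogen or hydrogenation, and two of them sit next to phenols (C6 prenyl beside C5-OH, C3 prenyl beside C2'-OH) onto which they can cyclise. The free hydroxyquinol ring is easily oxidised by air, so the phenols should stay masked as methoxymethyl (MOM) ethers until the last step. The enabling feature is that O1–C8a and C4–C4a lie on neighbouring ring A carbons while the other four ring A carbons are already substituted. Ring A can therefore enter as a tetrasubstituted aryne whose two reactive carbons become C8a and C4a, with the C5 oxygen next to the triple bond steering the addition. Ring A with its acyl group at C4a is also symmetric about the C4a–C7 axis, so it can be built from symmetric 3,5-dihydroxyanisole, provided the two oxygens are told apart once.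

## Retrosynthesis

**Unmasking and the C3 prenyl group.** Target 27 is traced to its tetra-MOM ether 26, so that the last step is a mild acetal cleavage. In 26 the C3–CH2 bond is cut, giving 3-iodoflavone 25, and the C3–I bond in turn leads back to flavone 23. C3 is the only ring position flanked by the carbonyl and the C2 aryl group, so it can be addressed by deprotonation. The alternative of carrying the prenyl group through ring closure is not open, because C3 originates as an alkyne carbon. The forward steps must lithiate C3 without disturbing three allylic side chains and must deliver the prenyl group through its unsubstituted terminus.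

**Ring C.** Cutting O1–C2 of 23 gives ortho-hydroxyaryl ynone 21. This cut is preferred to C2–C1' (arylation of a chromone) or C2–C3 (diketone chemistry needing acid cyclodehydration), because 21 is an open chain of two arenes joined by a three-carbon unit and closes under mild amine catalysis. The forward step must close 6-endo and not 5-exo.

**The key disconnection.** Both O1–C8a and C4–C4a of 21 are cut at once. This gives aryne precursor 12, a 2-(trimethylsilyl)aryl triflate carrying all four ring A substituents, and arylpropiolic acid 17. Neighbouring cuts would attach an acetylide or an acyl cation to an already hexasubstituted arene. The aryne insertion forms both bonds from two fragments of similar size and needs no Lewis or Brønsted acid. The forward step must put the carboxylate oxygen on C8a, not C4a, and must transfer the acyl group to carbon before the aryl anion is protonated.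

**Ring A building block.** Triflate 12 comes from phenol 11, and 11 from symmetric bis-MOM ether 9 by release of one of its two equivalent oxygens. Compound 9 is taken apart at its three ring–substituent bonds: the two prenyl groups (from prenyl bromide 5, via 7) and the silyl group (via 4), back to bis-MOM ether 2 and 3,5-dihydroxyanisole 1. Direct C-prenylation of 1 would not distinguish its three nucleophilic ring carbons. Directed lithiation does: the carbon between the two MOM ethers is metalated first, which is where silicon must go, and the silyl group then blocks that site so that only the two carbons flanking the methoxy group remain for prenylation.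

**Ring B building block.** Acid 17 is cut at the C–CO2H bond to lithium acetylide 16, which comes from dibromoalkene 15 and this from aldehyde 14, the tris-MOM ether of 2,4,5-trihydroxybenzaldehyde 13. This homologation uses the aldehyde carbon already present in 13 and avoids preparing an aryl halide for a Sonogashira coupling followed by ester hydrolysis.

## Roads not taken

Alternative 1: The cut is O1–C8a, made by intramolecular SNAr. The enolate oxygen of 2-prenyl-1,3-diketone A2, whose ring A ketone carries two equivalent ortho fluorides, would displace one fluoride and give 5-fluoroflavone A1 with all three prenyl groups in place.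
- Merits: the two fluorides are equivalent, so there is no regiochemical question. The C3 prenyl group enters by simple C-alkylation of a diketone, which is better than the chosen plan, where it costs a lithiation and a cross-coupling (steps 12 and 13).
- Weak points: the remaining C5 fluoride must be exchanged for oxygen on a carbon flanked by a prenyl group, using an oxygen nucleophile on a chromone that opens readily by attack at C2. The pentasubstituted difluoro ketone needs metalations next to fluorine, where aryne loss threatens.
- Comparison: the chosen plan has oxygen at C5 from the first step and forms the aryl–oxygen bond without a leaving group to repair afterwards. It sets this against the easier C3 prenylation of A1.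

Alternative 2: The cut is at the two ring A prenyl bonds, C6–CH2 and C8–CH2. Heating bis(1,1-dimethylallyl) ether A4 would send each allyl group by ortho-Claisen rearrangement to its only free ortho carbon and give diprenyl acetophenone A3.
- Merits: the step is thermal and reagent-free, symmetry guarantees the regiochemistry, and it avoids both the lithiation next to a prenyl group (step 4) and the single unmasking of two equivalent ethers (step 5). In the decoration of ring A this road is the better one.
- Weak points: the key step forms no bond of ring C. From A3 the flavone still needs aroylation, acyl migration, C-prenylation and a cyclodehydration, which is normally acid-driven and would meet two free ortho-prenyl phenols. A4 needs two tertiary ethers on a chelated, hindered dihydroxy ketone, and such ethers tend to fragment or give chromans on heating.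
- Comparison: the chosen plan makes the two bonds that join ring A to the rest in one acid-free step. It sets that against the cleaner prenyl placement of the Claisen route.

Alternative 3: The cut goes through ring A itself (C5–C6, C7–C8 and C4a–C5). Irradiation of pyranone diazoketone A6 would give a vinylketene by Wolff rearrangement, which would take up alkoxyalkyne A7 and electrocyclise to A5, the target with only ring B still protected.
- Merits: this is the most convergent road. All four ring A substituents are placed by the mechanism, the C5 hydroxyl emerges free, and only one deprotection would follow. In step count after fragment union it beats the chosen plan.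
- Weak points: A6 is a multistep target in its own right. Its diazo carbon carries a prenyl methylene, so hydrogen shift or cyclopropanation can compete with the Wolff step. The 2-aryl-4-pyranone chromophore is photoactive at the wavelength needed, and A7 is a labile skipped enyne.
- Comparison: the chosen plan is longer after the union but uses two simple, stable partners and a known bond-forming pattern.

Key step: step 10

Assumption: compounds 1, 5 and 13 and tributyl(3-methylbut-2-enyl)stannane are purchased; the target has no stereocentre, so only racemic fallback alcohol F2 contains one.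

## Route

Step 1
Reactants: 1 3,5-dihydroxyanisole
Product: 2 1-methoxy-3,5-bis(methoxymethoxy)benzene
Conditions: MOMCl, i-Pr2NEt, CH2Cl2, 0 °C to rt
Reagents that add atoms: chloromethyl methyl ether (MOMCl), COCCl
Why: Both phenols are alkylated by the reactive α-chloro ether under amine base (Williamson-type acetal formation); MOM is chosen because it is a strong oxygen director for the three lithiations that follow and can be removed at the end without Lewis acid.

Step 2
Reactants: 2 1-methoxy-3,5-bis(methoxymethoxy)benzene
Product: 4 [4-methoxy-2,6-bis(methoxymethoxy)phenyl]trimethylsilane, via aryllithium 3 (not isolated)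
Conditions: n-BuLi, THF, 0 °C; TMSCl, −78 °C to rt
Reagents that add atoms: chlorotrimethylsilane, C[Si](C)(C)Cl
Why: Directed ortho-metalation; the carbon between the two MOM ethers is doubly coordinated and should be lithiated in preference to the two carbons beside the methoxy group, and the silyl quench installs the future aryne trigger while blocking this site for steps 3 and 4.

Step 3
Reactants: 4 [4-methoxy-2,6-bis(methoxymethoxy)phenyl]trimethylsilane; 5 prenyl bromide
Product: 7 [4-methoxy-2,6-bis(methoxymethoxy)-3-(3-methylbut-2-enyl)phenyl]trimethylsilane, via aryllithium 6 (not isolated)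
Conditions: s-BuLi, TMEDA, THF, −78 °C; CuBr·SMe2 (10 mol %), 5, −78 to 0 °C
Reagents that add atoms: none
Why: Directed ortho-metalation at one of the two equivalent remaining ring hydrogens (between OMe and OMOM), then copper-catalysed allylic substitution of 5 at its unsubstituted terminus, which gives the linear prenyl group.

Step 4
Reactants: 7 [4-methoxy-2,6-bis(methoxymethoxy)-3-(3-methylbut-2-enyl)phenyl]trimethylsilane; 5 prenyl bromide
Product: 9 [4-methoxy-2,6-bis(methoxymethoxy)-3,5-bis(3-methylbut-2-enyl)phenyl]trimethylsilane, via aryllithium 8 (not isolated)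
Conditions: s-BuLi, TMEDA, THF, −78 °C; CuBr·SMe2 (10 mol %), 5, −78 to 0 °C
Reagents that add atoms: none
Why: The same directed ortho-metalation and copper-catalysed prenylation at the last ring hydrogen; at −78 °C the coordination-assisted ring deprotonation should outrun removal of the benzylic-allylic hydrogens of the first prenyl group.

Step 5
Reactants: 9 [4-methoxy-2,6-bis(methoxymethoxy)-3,5-bis(3-methylbut-2-enyl)phenyl]trimethylsilane
Product: 11 3-methoxy-5-(methoxymethoxy)-2,4-bis(3-methylbut-2-enyl)-6-(trimethylsilyl)phenol, via aryl trimethylsilyl ether 10 (not isolated)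
Conditions: TMSOTf (1 equiv), 2,2'-bipyridyl, CH2Cl2, 0 °C; then H2O, NaHCO3
Reagents that add atoms: none
Why: Silyl triflate–bipyridyl cleavage of an aromatic MOM ether, which converts the acetal under buffered, non-protic conditions into the aryl silyl ether that water then hydrolyses; no Brønsted acid meets the very electron-rich aryl–silicon bond or the prenyl groups, and one equivalent of reagent with recovery of unreacted 9 is meant to hold the reaction at one of the two equivalent ethers.

Step 6
Reactants: 11 3-methoxy-5-(methoxymethoxy)-2,4-bis(3-methylbut-2-enyl)-6-(trimethylsilyl)phenol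
Product: 12 3-methoxy-5-(methoxymethoxy)-2,4-bis(3-methylbut-2-enyl)-6-(trimethylsilyl)phenyl trifluoromethanesulfonate
Conditions: KN(SiMe3)2, THF, −78 °C; PhNTf2, −78 °C to rt; aq. NH4Cl
Reagents that add atoms: N-phenylbis(trifluoromethanesulfonimide), O=S(=O)(N(c1ccccc1)S(=O)(=O)C(F)(F)F)C(F)(F)F
Why: O-sulfonylation of the potassium phenoxide with a mild triflyl donor; the other ring oxygen is still a MOM ether, so no phenoxide can sit beside silicon once the triflate is present and the aryne is not released early.

Step 7
Reactants: 13 2,4,5-trihydroxybenzaldehyde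
Product: 14 2,4,5-tris(methoxymethoxy)benzaldehyde
Conditions: MOMCl, i-Pr2NEt, DMF, 0 to 40 °C, argon
Reagents that add atoms: chloromethyl methyl ether (MOMCl), COCCl
Why: Threefold acetal formation at the phenols; the chelated 2-hydroxyl reacts last and argon protects the electron-rich ring from air oxidation under base.

Step 8
Reactants: 14 2,4,5-tris(methoxymethoxy)benzaldehyde
Product: 15 1-(2,2-dibromoethenyl)-2,4,5-tris(methoxymethoxy)benzene
Conditions: CBr4, PPh3, Et3N, CH2Cl2, 0 °C
Reagents that add atoms: carbon tetrabromide, BrC(Br)(Br)Br
Why: First stage of the Corey–Fuchs reaction, a Wittig-type olefination by the dibromomethylene ylide formed from CBr4 and PPh3; Et3N keeps the medium from turning acidic toward the MOM ethers.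

Step 9
Reactants: 15 1-(2,2-dibromoethenyl)-2,4,5-tris(methoxymethoxy)benzene
Product: 17 3-[2,4,5-tris(methoxymethoxy)phenyl]prop-2-ynoic acid, via lithium acetylide 16 (not isolated)
Conditions: n-BuLi (2.2 equiv), THF, −78 °C; CO2, −78 to 0 °C; cold 1 M HCl to pH 2
Reagents that add atoms: carbon dioxide, O=C=O
Why: Second stage of the Corey–Fuchs reaction: bromine–lithium exchange, loss of LiBr with 1,2-shift and deprotonation give the lithium acetylide, which CO2 carboxylates; brief cold acidification frees the acid without cleaving the acetals.

Step 10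
Reactants: 12 3-methoxy-5-(methoxymethoxy)-2,4-bis(3-methylbut-2-enyl)-6-(trimethylsilyl)phenyl trifluoromethanesulfonate; 17 3-[2,4,5-tris(methoxymethoxy)phenyl]prop-2-ynoic acid
Product: 21 1-[2-hydroxy-4-methoxy-6-(methoxymethoxy)-3,5-bis(3-methylbut-2-enyl)phenyl]-3-[2,4,5-tris(methoxymethoxy)phenyl]prop-2-yn-1-one, via aryne 18 (not isolated), via aryl anion 19 (not isolated), via benzoxetene alkoxide 20 (not isolated)
Conditions: 12 (1.5 equiv), CsF (4 equiv), THF, sealed tube, 110 °C; pH 7 phosphate buffer
Reagents that add atoms: none
Why: Fluoride attacks the silicon of 12 and triflate leaves, releasing aryne 18. The cesium carboxylate of 17 adds through oxygen to C8a, the aryne carbon remote from the MOM ether, because the inductively withdrawing C5 oxygen distorts the triple bond and stabilises the developing charge at the adjacent C4a (anion 19); this electronic bias should outweigh the steric demand of the prenyl methylene at C8. The aryl anion, held beside the ester, attacks the acyl carbon in a transient 4-exo-trig closure to alkoxide 20, whose four-membered ring opens by C–O cleavage to the phenoxide of 21, so that O1–C8a and C4–C4a are formed and no ring remains. The closest known reaction type is the insertion of arynes into the C–O bond of carboxylic acids, arylpropiolic acids included, which gives ortho-hydroxyaryl ketones. Heating in THF, which offers no acidic hydrogen, favours acyl transfer over protonation of 19 to the simple aryl ester. No stereocentre is formed. The step needs chemoselectivity for the carboxylate over the alkyne and the prenyl double bonds as aryne partners, which the anionic oxygen nucleophile secures, and it runs without any acid that could harm the prenyl groups or the acetals.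

Step 11
Reactants: 21 1-[2-hydroxy-4-methoxy-6-(methoxymethoxy)-3,5-bis(3-methylbut-2-enyl)phenyl]-3-[2,4,5-tris(methoxymethoxy)phenyl]prop-2-yn-1-one
Product: 23 7-methoxy-5-(methoxymethoxy)-6,8-bis(3-methylbut-2-enyl)-2-[2,4,5-tris(methoxymethoxy)phenyl]chromen-4-one, via enaminone 22 (not isolated)
Conditions: Et2NH, EtOH, 50 °C
Reagents that add atoms: none
Why: Conjugate addition of Et2NH to the ynone gives enaminone 22, and the free phenol then displaces the amine by addition–elimination at C2 (6-endo closure), a path that cannot lead to the 5-exo aurone.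

Step 12
Reactants: 23 7-methoxy-5-(methoxymethoxy)-6,8-bis(3-methylbut-2-enyl)-2-[2,4,5-tris(methoxymethoxy)phenyl]chromen-4-one
Product: 25 3-iodo-7-methoxy-5-(methoxymethoxy)-6,8-bis(3-methylbut-2-enyl)-2-[2,4,5-tris(methoxymethoxy)phenyl]chromen-4-one, via 3-lithioflavone 24 (not isolated)
Conditions: LiN(i-Pr)2, THF, −78 °C; I2, −78 °C; aq. Na2S2O3
Reagents that add atoms: iodine, II
Why: Flavones are deprotonated at C3 by lithium amides at −78 °C (the vinylic hydrogen α to the carbonyl, here also next to the ortho MOM ether of ring B), and iodine traps vinyllithium 24 at once at low temperature, before ring opening or alkene iodination can compete.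

Step 13
Reactants: 25 3-iodo-7-methoxy-5-(methoxymethoxy)-6,8-bis(3-methylbut-2-enyl)-2-[2,4,5-tris(methoxymethoxy)phenyl]chromen-4-one
Product: 26 7-methoxy-5-(methoxymethoxy)-3,6,8-tris(3-methylbut-2-enyl)-2-[2,4,5-tris(methoxymethoxy)phenyl]chromen-4-one
Conditions: Bu3SnCH2CH=CMe2, Pd(PPh3)4 (5 mol %), DMF, 90 °C
Reagents that add atoms: tributyl(3-methylbut-2-enyl)stannane, CCCC[Sn](CCCC)(CCCC)CC=C(C)C
Why: Stille coupling: oxidative addition of zerovalent palladium into the C3–I bond, transmetalation from the allylstannane and reductive elimination at the unsubstituted allyl terminus give the linear prenyl group; the neutral conditions leave the acetals and the other two prenyl groups alone.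

Step 14
Reactants: 26 7-methoxy-5-(methoxymethoxy)-3,6,8-tris(3-methylbut-2-enyl)-2-[2,4,5-tris(methoxymethoxy)phenyl]chromen-4-one
Product: 27 5-hydroxy-7-methoxy-3,6,8-tris(3-methylbut-2-enyl)-2-(2,4,5-trihydroxyphenyl)chromen-4-one (CNP0330304.0)
Conditions: 3 M aq. HCl, MeOH, 45 °C, argon
Reagents that add atoms: none
Why: Acid-catalysed transacetalisation of the four MOM ethers to dimethoxymethane in methanol; dilute acid at moderate temperature under argon is meant to unmask the phenols faster than a prenyl group can cyclise onto a neighbouring hydroxyl and to keep the hydroxyquinol ring from oxidising.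

## Compound list

1 | 3,5-dihydroxyanisole (5-methoxybenzene-1,3-diol) | COc1cc(O)cc(O)c1 | starting material
2 | 1-methoxy-3,5-bis(methoxymethoxy)benzene | COCOc1cc(OC)cc(OCOC)c1 | intermediate
3 | [4-methoxy-2,6-bis(methoxymethoxy)phenyl]lithium | [Li]c1c(OCOC)cc(OC)cc1OCOC | intermediate
4 | [4-methoxy-2,6-bis(methoxymethoxy)phenyl]trimethylsilane | COc1cc(OCOC)c([Si](C)(C)C)c(OCOC)c1 | intermediate
5 | prenyl bromide (1-bromo-3-methylbut-2-ene) | CC(C)=CCBr | starting material
6 | [6-methoxy-2,4-bis(methoxymethoxy)-3-(trimethylsilyl)phenyl]lithium | [Li]c1c(OC)cc(OCOC)c([Si](C)(C)C)c1OCOC | intermediate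
7 | [4-methoxy-2,6-bis(methoxymethoxy)-3-(3-methylbut-2-enyl)phenyl]trimethylsilane | COc1cc(OCOC)c([Si](C)(C)C)c(OCOC)c1CC=C(C)C | intermediate
8 | [2-methoxy-4,6-bis(methoxymethoxy)-3-(3-methylbut-2-enyl)-5-(trimethylsilyl)phenyl]lithium | [Li]c1c(OC)c(CC=C(C)C)c(OCOC)c([Si](C)(C)C)c1OCOC | intermediate
9 | [4-methoxy-2,6-bis(methoxymethoxy)-3,5-bis(3-methylbut-2-enyl)phenyl]trimethylsilane | COc1c(CC=C(C)C)c(OCOC)c([Si](C)(C)C)c(OCOC)c1CC=C(C)C | intermediate
10 | trimethyl[3-methoxy-5-(methoxymethoxy)-2,4-bis(3-methylbut-2-enyl)-6-(trimethylsilyl)phenoxy]silane | COc1c(CC=C(C)C)c(OCOC)c([Si](C)(C)C)c(O[Si](C)(C)C)c1CC=C(C)C | intermediate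
11 | 3-methoxy-5-(methoxymethoxy)-2,4-bis(3-methylbut-2-enyl)-6-(trimethylsilyl)phenol | COc1c(CC=C(C)C)c(OCOC)c([Si](C)(C)C)c(O)c1CC=C(C)C | intermediate
12 | 3-methoxy-5-(methoxymethoxy)-2,4-bis(3-methylbut-2-enyl)-6-(trimethylsilyl)phenyl trifluoromethanesulfonate | COc1c(CC=C(C)C)c(OCOC)c([Si](C)(C)C)c(OS(=O)(=O)C(F)(F)F)c1CC=C(C)C | intermediate
13 | 2,4,5-trihydroxybenzaldehyde | O=Cc1cc(O)c(O)cc1O | starting material
14 | 2,4,5-tris(methoxymethoxy)benzaldehyde | O=Cc1cc(OCOC)c(OCOC)cc1OCOC | intermediate
15 | 1-(2,2-dibromoethenyl)-2,4,5-tris(methoxymethoxy)benzene | BrC(Br)=Cc1cc(OCOC)c(OCOC)cc1OCOC | intermediate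
16 | lithium [2,4,5-tris(methoxymethoxy)phenyl]ethynide | [Li]C#Cc1cc(OCOC)c(OCOC)cc1OCOC | intermediate
17 | 3-[2,4,5-tris(methoxymethoxy)phenyl]prop-2-ynoic acid | OC(=O)C#Cc1cc(OCOC)c(OCOC)cc1OCOC | intermediate
18 | 1,2-didehydro-5-methoxy-3-(methoxymethoxy)-4,6-bis(3-methylbut-2-enyl)benzene (the aryne) | COC1=C(CC=C(C)C)C#CC(OCOC)=C1CC=C(C)C | intermediate
19 | cesium 4-methoxy-6-(methoxymethoxy)-3,5-bis(3-methylbut-2-enyl)-2-{3-[2,4,5-tris(methoxymethoxy)phenyl]prop-2-ynoyloxy}benzenide | O=C(C#Cc1cc(OCOC)c(OCOC)cc1OCOC)Oc1[c-]c(OCOC)c(CC=C(C)C)c(OC)c1CC=C(C)C.[Cs+] | intermediate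
20 | cesium 5-methoxy-3-(methoxymethoxy)-4,6-bis(3-methylbut-2-enyl)-2-{[2,4,5-tris(methoxymethoxy)phenyl]ethynyl}-2H-benzoxet-2-olate | [O-]C1(C#Cc2cc(OCOC)c(OCOC)cc2OCOC)Oc2c(CC=C(C)C)c(OC)c(CC=C(C)C)c(OCOC)c12.[Cs+] | intermediate
21 | 1-[2-hydroxy-4-methoxy-6-(methoxymethoxy)-3,5-bis(3-methylbut-2-enyl)phenyl]-3-[2,4,5-tris(methoxymethoxy)phenyl]prop-2-yn-1-one | O=C(C#Cc1cc(OCOC)c(OCOC)cc1OCOC)c1c(O)c(CC=C(C)C)c(OC)c(CC=C(C)C)c1OCOC | intermediate
22 | 3-(diethylamino)-1-[2-hydroxy-4-methoxy-6-(methoxymethoxy)-3,5-bis(3-methylbut-2-enyl)phenyl]-3-[2,4,5-tris(methoxymethoxy)phenyl]prop-2-en-1-one (alkene geometry not defined; both isomers close) | CCN(CC)C(=CC(=O)c1c(O)c(CC=C(C)C)c(OC)c(CC=C(C)C)c1OCOC)c1cc(OCOC)c(OCOC)cc1OCOC | intermediate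
23 | 7-methoxy-5-(methoxymethoxy)-6,8-bis(3-methylbut-2-enyl)-2-[2,4,5-tris(methoxymethoxy)phenyl]chromen-4-one | COc1c(CC=C(C)C)c(OCOC)c2c(=O)cc(-c3cc(OCOC)c(OCOC)cc3OCOC)oc2c1CC=C(C)C | intermediate
24 | {7-methoxy-5-(methoxymethoxy)-6,8-bis(3-methylbut-2-enyl)-4-oxo-2-[2,4,5-tris(methoxymethoxy)phenyl]chromen-3-yl}lithium | COc1c(CC=C(C)C)c(OCOC)c2c(=O)c([Li])c(-c3cc(OCOC)c(OCOC)cc3OCOC)oc2c1CC=C(C)C | intermediate
25 | 3-iodo-7-methoxy-5-(methoxymethoxy)-6,8-bis(3-methylbut-2-enyl)-2-[2,4,5-tris(methoxymethoxy)phenyl]chromen-4-one | COc1c(CC=C(C)C)c(OCOC)c2c(=O)c(I)c(-c3cc(OCOC)c(OCOC)cc3OCOC)oc2c1CC=C(C)C | intermediate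
26 | 7-methoxy-5-(methoxymethoxy)-3,6,8-tris(3-methylbut-2-enyl)-2-[2,4,5-tris(methoxymethoxy)phenyl]chromen-4-one | COc1c(CC=C(C)C)c(OCOC)c2c(=O)c(CC=C(C)C)c(-c3cc(OCOC)c(OCOC)cc3OCOC)oc2c1CC=C(C)C | intermediate
27 | 5-hydroxy-7-methoxy-3,6,8-tris(3-methylbut-2-enyl)-2-(2,4,5-trihydroxyphenyl)chromen-4-one (CNP0330304.0) | COc1c(CC=C(C)C)c(O)c2c(=O)c(CC=C(C)C)c(-c3cc(O)c(O)cc3O)oc2c1CC=C(C)C | target

## Step count and least certain steps

Total: 14 steps. Longest linear sequence: 11 steps (steps 1–6, then 10–14); the ring B branch (steps 7–9) joins at step 10.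

**Step 10 (key step).** Four processes could erode it:
- protonation of the aryl anion before acyl transfer, which would stop at the simple O-aryl ester;
- partial loss of regiocontrol if the steric push of the C8 prenyl methylene competes with the electronic bias of the C5 oxygen;
- conjugate closure of the product phenoxide in the flask, where the 6-endo mode only anticipates step 11 and gives 23, but the 5-exo mode is a loss;
- thermal decarboxylation of the electron-rich propiolic acid.

Fallback: the same aryne is generated from 12 with CsF in DMF, where it inserts into the formamide C=O bond with the same orientation. Aqueous work-up gives 2-hydroxy-4-methoxy-6-(methoxymethoxy)-3,5-bis(3-methylbut-2-enyl)benzaldehyde F1. Addition of lithium acetylide 16 (two equivalents, generated from 15 as in step 9 and used before carboxylation) gives racemic 1-[2-hydroxy-4-methoxy-6-(methoxymethoxy)-3,5-bis(3-methylbut-2-enyl)phenyl]-3-[2,4,5-tris(methoxymethoxy)phenyl]prop-2-yn-1-ol F2. Oxidation with MnO2 in CH2Cl2 returns to the route at 21. The bonds O1–C8a and C4–C4a are still made on the aryne; only the acyl oxidation level is reached in a later step.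

**Step 4.** The base may remove the doubly activated benzylic-allylic hydrogens of the prenyl group already present, which would lead to side-chain alkylation or alkene migration. Fallback: it sets out from 4 and never exposes a prenyl group to the deprotonating base.
- Aryllithium 6, made as in step 3, is quenched with BrCl2CCCl2Br to give [3-bromo-4-methoxy-2,6-bis(methoxymethoxy)phenyl]trimethylsilane F3.
- The last ring hydrogen of F3 is removed with lithium 2,2,6,6-tetramethylpiperidide at −78 °C, which does not exchange with the bromide, and copper-catalysed prenylation with 5 gives [3-bromo-4-methoxy-2,6-bis(methoxymethoxy)-5-(3-methylbut-2-enyl)phenyl]trimethylsilane F4.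
- Bromine–lithium exchange on F4 with t-BuLi at −78 °C, which is far faster than any deprotonation, gives aryllithium 8, and prenylation as in step 4 returns to the route at 9.

**Step 5.** Both MOM ethers are equivalent, so cleavage may run on to the doubly unmasked compound, and any adventitious acid may protodesilylate the electron-rich ring carbon. Fallback: it sets out from 9.
- Excess TMSOTf and 2,2'-bipyridyl convert both acetals and give [4-methoxy-3,5-bis(3-methylbut-2-enyl)-2,6-bis(trimethylsilyloxy)phenyl]trimethylsilane F5 without aqueous hydrolysis.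
- One equivalent of MeLi in THF cleaves a single O–Si bond, since the negative charge of the first phenoxide should slow attack at the second silyl ether, and gives lithium 3-methoxy-2,4-bis(3-methylbut-2-enyl)-6-(trimethylsilyl)-5-(trimethylsilyloxy)phenoxide F6.
- Alkylation of F6 with MOMCl returns to the route at silyl ether 10, which is hydrolysed to 11 as in step 5.

**Step 12.** The 3-lithio species may open by β-elimination of the ring oxygen (the reverse of step 11) if the temperature rises, the base may instead deprotonate a prenyl methylene or a ring B position beside a MOM ether, and iodine may add to an alkene. Fallback: it sets out from 21. Enaminone 22 is formed with Et2NH as in step 11 but at room temperature, then treated with one equivalent of I2. Iodination at the nucleophilic enaminone carbon, followed by closure of the phenol with loss of the amine, gives 25 directly, where the fallback returns to the route. No strong base is involved and the electrophile is consumed by the most nucleophilic carbon present.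

**Step 14.** Acid may induce cyclisation of the C6 or C3 prenyl group onto the newly freed C5 or C2' hydroxyl, and the free hydroxyquinol ring may be oxidised by air. Fallback: it sets out from 26. TMSOTf and 2,2'-bipyridyl in CH2Cl2 exchange all four acetals for silyl ethers without any Brønsted acid, giving 7-methoxy-3,6,8-tris(3-methylbut-2-enyl)-5-(trimethylsilyloxy)-2-[2,4,5-tris(trimethylsilyloxy)phenyl]chromen-4-one F7. Neutral hydrolysis of F7 in degassed aqueous methanol returns to the route at 27.

## Further compounds

F1 | step 10 | 2-hydroxy-4-methoxy-6-(methoxymethoxy)-3,5-bis(3-methylbut-2-enyl)benzaldehyde | O=Cc1c(O)c(CC=C(C)C)c(OC)c(CC=C(C)C)c1OCOC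
F2 | step 10 | 1-[2-hydroxy-4-methoxy-6-(methoxymethoxy)-3,5-bis(3-methylbut-2-enyl)phenyl]-3-[2,4,5-tris(methoxymethoxy)phenyl]prop-2-yn-1-ol (racemic) | OC(C#Cc1cc(OCOC)c(OCOC)cc1OCOC)c1c(O)c(CC=C(C)C)c(OC)c(CC=C(C)C)c1OCOC
F3 | step 4 | [3-bromo-4-methoxy-2,6-bis(methoxymethoxy)phenyl]trimethylsilane | COc1cc(OCOC)c([Si](C)(C)C)c(OCOC)c1Br
F4 | step 4 | [3-bromo-4-methoxy-2,6-bis(methoxymethoxy)-5-(3-methylbut-2-enyl)phenyl]trimethylsilane | COc1c(Br)c(OCOC)c([Si](C)(C)C)c(OCOC)c1CC=C(C)C
F5 | step 5 | [4-methoxy-3,5-bis(3-methylbut-2-enyl)-2,6-bis(trimethylsilyloxy)phenyl]trimethylsilane | COc1c(CC=C(C)C)c(O[Si](C)(C)C)c([Si](C)(C)C)c(O[Si](C)(C)C)c1CC=C(C)C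
F6 | step 5 | lithium 3-methoxy-2,4-bis(3-methylbut-2-enyl)-6-(trimethylsilyl)-5-(trimethylsilyloxy)phenoxide | COc1c(CC=C(C)C)c([O-])c([Si](C)(C)C)c(O[Si](C)(C)C)c1CC=C(C)C.[Li+]
F0 | step 12 | none | none
F7 | step 14 | 7-methoxy-3,6,8-tris(3-methylbut-2-enyl)-5-(trimethylsilyloxy)-2-[2,4,5-tris(trimethylsilyloxy)phenyl]chromen-4-one | COc1c(CC=C(C)C)c(O[Si](C)(C)C)c2c(=O)c(CC=C(C)C)c(-c3cc(O[Si](C)(C)C)c(O[Si](C)(C)C)cc3O[Si](C)(C)C)oc2c1CC=C(C)C
A1 | alternative 1 | 5-fluoro-7-methoxy-3,6,8-tris(3-methylbut-2-enyl)-2-[2,4,5-tris(methoxymethoxy)phenyl]chromen-4-one | COc1c(CC=C(C)C)c(F)c2c(=O)c(CC=C(C)C)c(-c3cc(OCOC)c(OCOC)cc3OCOC)oc2c1CC=C(C)C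
A2 | alternative 1 | 1-[2,6-difluoro-4-methoxy-3,5-bis(3-methylbut-2-enyl)phenyl]-2-(3-methylbut-2-enyl)-3-[2,4,5-tris(methoxymethoxy)phenyl]propane-1,3-dione | COc1c(CC=C(C)C)c(F)c(C(=O)C(CC=C(C)C)C(=O)c2cc(OCOC)c(OCOC)cc2OCOC)c(F)c1CC=C(C)C
A3 | alternative 2 | 1-[2,6-dihydroxy-4-methoxy-3,5-bis(3-methylbut-2-enyl)phenyl]ethanone | CC(=O)c1c(O)c(CC=C(C)C)c(OC)c(CC=C(C)C)c1O
A4 | alternative 2 | 1-[4-methoxy-2,6-bis(2-methylbut-3-en-2-yloxy)phenyl]ethanone | CC(=O)c1c(OC(C)(C)C=C)cc(OC)cc1OC(C)(C)C=C
A5 | alternative 3 | 5-hydroxy-7-methoxy-3,6,8-tris(3-methylbut-2-enyl)-2-[2,4,5-tris(methoxymethoxy)phenyl]chromen-4-one | COc1c(CC=C(C)C)c(O)c2c(=O)c(CC=C(C)C)c(-c3cc(OCOC)c(OCOC)cc3OCOC)oc2c1CC=C(C)C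
A6 | alternative 3 | 6-(2-diazo-5-methylhex-4-enoyl)-3-(3-methylbut-2-enyl)-2-[2,4,5-tris(methoxymethoxy)phenyl]pyran-4-one | O=c1cc(C(=O)C(=[N+]=[N-])CC=C(C)C)oc(-c2cc(OCOC)c(OCOC)cc2OCOC)c1CC=C(C)C
A7 | alternative 3 | 1-methoxy-5-methylhex-4-en-1-yne | COC#CCC=C(C)C
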